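**Assumption:** compounds 4, 6, 11 and 13 are purchased. Lignan labels: C7–C9 = guaiacyl half of the furofuran, C7'–C9' = syringyl half, C7''–C9'' = glycerol chain; the target SMILES reads as (7R,7'R,8S,8'S,7''R,8''S), i.e. a (−)-medioresinol core carrying an erythro side chain.

## Retrosynthetic overview

1. C7''–C8'' is cut by an auxiliary-controlled anti-glycolate aldol between a medioresinol aryloxyacetyl imide and vanillin acetate; the imide carbonyl becomes C9''H2OH.
2. The aryl ether O–CH2 bond is cut by O-alkylation of the less hindered guaiacyl phenol of (−)-medioresinol.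
3. Key step: both C7–O9' and C7'–O9 bonds are cut back to benzylic C–H bonds of an acyclic (8S,8'S) seco-lignan tetrol, closed forward by double oxidative dearomatisation to p-quinone methides.
4. C8–C8' is cut by oxidative cross-coupling of two Evans imide enolates (dihydroferuloyl and dihydrosinapoyl).
5. Ring order: no ring exists before step 6; both tetrahydrofuran rings form in that one operation (syringyl side expected first).

## Route

**Step 1**
Reactants: 1, syringaldehyde; 2, Meldrum's acid
Product: 3, 3-(4-hydroxy-3,5-dimethoxyphenyl)propanoic acid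
Conditions: HCO2H–Et3N (5:2), 95 °C; then H2O, 100 °C
Reagents that add atoms: water, O (carboxyl OH); all other atoms come from 1 and 2
Why: One-pot reductive Knoevenagel (condensation, formate transfer hydrogenation of the arylidene Meldrum's acid, hydrolysis and decarboxylation) converts an electron-rich benzaldehyde directly into the 3-arylpropanoic acid; no stereocentre.

**Step 2**
Reactants: 3; 4, (R)-4-benzyl-oxazolidin-2-one
Product: 5, (R)-4-benzyl-3-[3-(3,5-dimethoxy-4-pivaloyloxyphenyl)propanoyl]oxazolidin-2-one
Conditions: NaH (2.1 equiv), THF, 0 °C; PivCl (2.2 equiv), −20 °C → rt; then 4, LiCl, Et3N, rt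
Reagents that add atoms: pivaloyl chloride, CC(C)(C)C(=O)Cl
Why: PivCl caps the phenoxide as a hindered pivalate (inert to LDA, removed later by LiAlH4) and turns the carboxylate into the mixed pivalic anhydride, which N-acylates the oxazolidinone at its unhindered carbonyl (mixed-anhydride/LiCl imide formation); no new stereocentre.

**Step 3**
Reactants: 6, 3-(4-hydroxy-3-methoxyphenyl)propanoic acid (dihydroferulic acid); 4
Product: 7, (R)-4-benzyl-3-[3-(3-methoxy-4-pivaloyloxyphenyl)propanoyl]oxazolidin-2-one
Conditions: NaH (2.1 equiv), THF, 0 °C; PivCl (2.2 equiv), −20 °C → rt; then 4, LiCl, Et3N, rt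
Reagents that add atoms: pivaloyl chloride, CC(C)(C)C(=O)Cl
Why: Same one-pot O-pivaloylation and mixed-anhydride N-acylation as step 2; no new stereocentre.

**Step 4**
Reactants: 5 (1.0 equiv); 7 (2.0 equiv)
Product: 8, (2S,3S)-2-(3-methoxy-4-pivaloyloxybenzyl)-3-(3,5-dimethoxy-4-pivaloyloxybenzyl)succinyl bis[(R)-4-benzyl-oxazolidin-2-one]
Conditions: LDA (3.1 equiv), THF, −78 °C; TiCl4 (3.1 equiv), −78 °C → rt; chromatography
Reagents that add atoms: none
Why: Oxidative enolate coupling of Evans imides (Ti(IV)-mediated): each chelated Z-enolate forms the new C8–C8' bond on the face anti to its 4-benzyl group, so the two (R)-auxiliaries impose the same sense and give the threo (2S,3S) succinate. Cross- versus homo-coupling is statistical (about two-thirds of 5 ends up in 8 with 7 in excess), and the two homodimers, which differ by one OMe each, are removed by chromatography.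

**Step 5**
Reactants: 8
Product: 9, (2S,3S)-2-(4-hydroxy-3-methoxybenzyl)-3-(4-hydroxy-3,5-dimethoxybenzyl)butane-1,4-diol
Conditions: LiAlH4 (8 equiv), THF, 0 °C → rt; Rochelle salt work-up
Reagents that add atoms: none
Why: Hydride reduction cleaves both N-acyl oxazolidinones to primary alcohols and both aryl pivalates to phenols in one operation; C8 and C8' are not epimerised and keep the S,S descriptors.

**Step 6 (key step)**
Reactants: 9
Product: 10, (−)-medioresinol, 4-[(1R,3aS,4R,6aS)-4-(4-hydroxy-3-methoxyphenyl)tetrahydro-1H,3H-furo[3,4-c]furan-1-yl]-2,6-dimethoxyphenol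
Conditions: DDQ (2.1 equiv, slow addition), NaHCO3 (solid), 1,4-dioxane, 0.005 M, 10 °C → rt
Reagents that add atoms: none
Why: Proposed new method: DDQ removes hydride from each p-hydroxybenzylic CH2 to give a dearomatised p-quinone methide, which is captured 5-exo by the 1,4-related primary hydroxyl (O9 onto C7', O9' onto C7) with re-aromatisation; each oxygen adds anti to the adjacent C8/C8' substituent, giving the exo,exo (7R,7'R) diaryl furofuran, with the cis ring fusion dictated by the (8S,8'S) backbone. The closest known chemistry is DDQ benzylic alkoxylation of 4-alkylphenols via quinone methides and the quinone-methide ring closures that form pinoresinol-type lignans.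

**Step 7**
Reactants: 10; 11, (S)-4-benzyl-3-(chloroacetyl)oxazolidin-2-one (1.0 equiv)
Product: 12, (S)-4-benzyl-3-{2-[4-((1R,3aS,4R,6aS)-4-(4-hydroxy-3,5-dimethoxyphenyl)tetrahydro-1H,3H-furo[3,4-c]furan-1-yl)-2-methoxyphenoxy]acetyl}oxazolidin-2-one
Conditions: K2CO3 (1.1 equiv), NaI (0.2 equiv), acetone, 0 °C → rt
Reagents that add atoms: none (all atoms come from 10 and 11)
Why: Finkelstein-assisted Williamson etherification (SN2 at the α-halo imide); with limiting electrophile the guaiacyl phenoxide, which has one free ortho position, should react faster than the syringyl phenoxide flanked by two OMe groups. The minor regioisomer and bis-ether are separated and 10 is recycled; no stereocentre is touched.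

**Step 8**
Reactants: 12; 13, vanillin acetate (4-formyl-2-methoxyphenyl acetate, 1.5 equiv)
Product: 14, (S)-4-benzyl-3-[(2R,3R)-3-(4-acetoxy-3-methoxyphenyl)-3-hydroxy-2-(aryloxy)propanoyl]oxazolidin-2-one, where aryloxy is the medioresinol guaiacyl oxygen
Conditions: MgCl2 (0.5 equiv), Et3N (4 equiv), TMSCl (3.5 equiv), EtOAc, rt; then citric acid, MeOH
Reagents that add atoms: none (TMS groups are removed in the work-up)
Why: Proposed new method: extension of the Evans magnesium-halide-catalysed direct anti-aldol (known for N-acyl oxazolidinones with aromatic aldehydes) to an α-aryloxyacetyl imide. Soft enolisation gives the Mg-chelated Z-enolate, which adds to the aldehyde on the face anti to the benzyl group with anti relative topicity, setting C8'' and C7'' as (2R,3R) in the imide (which becomes 8''S,7''R after reduction); TMSCl traps the aldolate and transiently masks the syringyl OH.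

**Step 9**
Reactants: 14
Product: 15, target
Conditions: LiBH4 (5 equiv), THF–MeOH, 0 °C → rt
Reagents that add atoms: none
Why: Reductive removal of the Evans auxiliary (hydride at the exocyclic imide carbonyl) gives the C9'' primary alcohol and the same reagent cleaves the aryl acetate; no stereocentre is altered.

## Compound list

1 | syringaldehyde | COc1cc(C=O)cc(OC)c1O | starting material
2 | Meldrum's acid | CC1(C)OC(=O)CC(=O)O1 | starting material
3 | 3-(4-hydroxy-3,5-dimethoxyphenyl)propanoic acid | COc1cc(CCC(=O)O)cc(OC)c1O | intermediate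
4 | (R)-4-benzyl-oxazolidin-2-one | O=C1N[C@H](Cc2ccccc2)CO1 | starting material
5 | (R)-4-benzyl-3-[3-(3,5-dimethoxy-4-pivaloyloxyphenyl)propanoyl]oxazolidin-2-one | COc1cc(CCC(=O)N2[C@H](Cc3ccccc3)COC2=O)cc(OC)c1OC(=O)C(C)(C)C | intermediate
6 | 3-(4-hydroxy-3-methoxyphenyl)propanoic acid | COc1cc(CCC(=O)O)ccc1O | starting material
7 | (R)-4-benzyl-3-[3-(3-methoxy-4-pivaloyloxyphenyl)propanoyl]oxazolidin-2-one | COc1cc(CCC(=O)N2[C@H](Cc3ccccc3)COC2=O)ccc1OC(=O)C(C)(C)C | intermediate
8 | (2S,3S)-2,3-dibenzylsuccinyl bis-imide (guaiacyl/syringyl, both O-pivaloyl) | O=C(N1[C@H](Cc2ccccc2)COC1=O)[C@@H](Cc1ccc(OC(=O)C(C)(C)C)c(OC)c1)[C@H](Cc1cc(OC)c(OC(=O)C(C)(C)C)c(OC)c1)C(=O)N1[C@H](Cc2ccccc2)COC1=O | intermediate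
9 | (2S,3S)-2-(4-hydroxy-3-methoxybenzyl)-3-(4-hydroxy-3,5-dimethoxybenzyl)butane-1,4-diol | OC[C@@H](Cc1ccc(O)c(OC)c1)[C@H](Cc1cc(OC)c(O)c(OC)c1)CO | intermediate
10 | (−)-medioresinol (7R,7'R,8S,8'S) | COc1cc([C@@H]2OC[C@@H]3[C@H]2CO[C@H]3c2cc(OC)c(O)c(OC)c2)ccc1O | intermediate
11 | (S)-4-benzyl-3-(chloroacetyl)oxazolidin-2-one | ClCC(=O)N1[C@@H](Cc2ccccc2)COC1=O | starting material
12 | medioresinol 4-O-(acetyl-(S)-oxazolidinone) ether | COc1cc([C@@H]2OC[C@@H]3[C@H]2CO[C@H]3c2cc(OC)c(O)c(OC)c2)ccc1OCC(=O)N1[C@@H](Cc2ccccc2)COC1=O | intermediate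
13 | vanillin acetate | CC(=O)Oc1ccc(C=O)cc1OC | starting material
14 | (2R,3R)-anti-aldol imide | CC(=O)Oc1ccc([C@@H](O)[C@H](C(=O)N2[C@@H](Cc3ccccc3)COC2=O)Oc2ccc([C@@H]3OC[C@@H]4[C@H]3CO[C@H]4c3cc(OC)c(O)c(OC)c3)cc2OC)cc1OC | intermediate
15 | target | COc1cc([C@@H](O)[C@H](CO)Oc2ccc([C@@H]3OC[C@@H]4[C@H]3CO[C@H]4c3cc(OC)c(O)c(OC)c3)cc2OC)ccc1O | target

## Step count and risks

Total steps: 9. Longest linear sequence: 8 (1 → 3 → 5 → 8 → 9 → 10 → 12 → 14 → 15).

Steps most likely to fail:

1. **Step 6 (double quinone-methide cyclisation).** Risks are over-oxidation of the product's benzylic ethers and Friedel–Crafts closure to an aryltetralin. Fallback: drop the C–H oxidation and bring C7/C7' in already oxygenated, by aldol additions of a succinate- or butyrolactone-derived enolate to O-protected vanillin and syringaldehyde, reduction to the 7,7'-dihydroxy tetrol, and acid-mediated SN1 double cyclodehydration.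
2. **Step 7 (guaiacyl versus syringyl O-alkylation).** The selectivity rests on sterics alone and may be modest. Fallback: differentiate by protecting groups — bis-TBS ether of 10, then one-pot CsF/DMF desilylation–alkylation, which unmasks only the unhindered guaiacyl silyl ether; the syringyl OTBS is kept until a final TBAF step.
3. **Step 8 (Mg-catalysed anti-aldol on an aryloxyacetyl imide).** Reactivity and anti selectivity are unproven for this substrate class. Fallback: set the erythro unit by inversion instead — Bu2BOTf syn-aldol of (S)-4-benzyl-3-(bromoacetyl)oxazolidin-2-one with 13 gives the syn bromohydrin, and SN2 displacement of bromide by the guaiacyl phenoxide of 10 (inversion at C8''), followed by LiBH4, leads to the same product.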